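Readings and results were computed on assumed constants, and the scatter is random.

I looked at the target first.

| setting | elm | maple | delta | gamma | theta | epsilon |
|---|---|---|---|---|---|---|
| starting material | 27 mM | 42 mM | 19 mM | 19 mM | 19 mM | 19 mM |
| coupling partner | 1.1 equiv | 1.1 equiv | 1.10 equiv | 1.10 equiv | 1.10 equiv | 1.10 equiv |
| temperature | 40 °C | 62 °C | 70 °C | 50 °C |  | 30 °C |
| remark | run made earlier | run made earlier |  |  | at 30 °C until 1.5 h, from then on at 70 °C |  |
| time |  |  | 8.0 h | 8.0 h | 8.0 h | 8.0 h |

- elm (time / h: target / %, side product / %): 6.00: 2, 0; 12.0: 0, 1; 20.0: 3, 3; 25.0: 1, 3; 40.0: 1, 12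
- maple (time / h: target / %, side product / %): 1.50: 0, 6; 3.00: 2, 13; 5.00: 1, 22; 6.00: 0, 28; 8.00: 3, 36

(scatter of a reading: 1.5 percentage points)



* the best flask by share of target in all that became target or side product; "all alike" if 1.5 percentage points covers them all (delta / gamma / theta / epsilon / all alike)
* share of target in all that became target or side product, delta
* share of target in all that became target or side product, gamma
* share of target in all that became target or side product, theta
* share of target in all that became target or side product, epsilon

The target readings showed no trend in either run within their scatter, so I held the target at one value, the frozen target level, the mean of the readings of both runs, 1.30%. The share then became that level over that level plus the side product. Straight lines from zero through the last readings gave side product over 8.0 h of 2.40% on elm's line and 36.0% on maple's line, so the reckoned shares were 35.1% and 3.49%. The two runs differ in charge as well as temperature, but I assumed that a hotter flask makes side product faster, in percent of the charge, whatever the charge. My reckoning therefore put delta, at 70 °C, under 3.49%, gamma, at 50 °C, between 3.49% and 35.1%, and epsilon, at 30 °C, above 35.1%. Theta, counting its 6.50 h at 70 °C on maple's line, came under 4.26%. So I picked epsilon.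

The forecast read the target as “a fragile intermediate at steady state” and gave its own numbers, not my limits: delta 3%, gamma 20%, theta 3%, epsilon 65%, best epsilon.

The flasks gave delta 2.56%, gamma 19.2%, theta 2.80% and epsilon 83.9%, with epsilon best. Epsilon stood 19 percentage points above the forecast.

    starting material ⇌ intermediate A (K = 7.70, k = 0.270 h⁻¹, Ea = 105 kJ mol⁻¹, ΔH = −40.0 kJ mol⁻¹)
    coupling partner + intermediate A → target (k = 0.450 M⁻¹ h⁻¹, Ea = 70.0 kJ mol⁻¹)
    starting material ⇌ intermediate B (K = 0.440, k = 0.410 h⁻¹, Ea = 95.0 kJ mol⁻¹, ΔH = −24.0 kJ mol⁻¹)
    coupling partner + intermediate A → intermediate C (k = 18.0 M⁻¹ h⁻¹, Ea = 81.0 kJ mol⁻¹)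
    intermediate C → side product (k = 0.0310 h⁻¹, Ea = 107 kJ mol⁻¹)
    coupling partner + intermediate C ⇌ intermediate D (K = 410 M⁻¹, k = 2.80 M⁻¹ h⁻¹, Ea = 73.0 kJ mol⁻¹, ΔH = −43.0 kJ mol⁻¹)
    (constants at 50 °C)

In delta at 0.361 h, intermediate A went to intermediate C 51 times faster than to target, a selectivity factor against the target. In delta at 0.361 h, intermediate C was made 7.17 times faster than it was used up, each step taken net. Epsilon at 8.00 h held target 0.0819%, less than the frozen level, and side product 0.0157%. Delta at 8.00 h held side product 67.1%, and the frozen level gave 1.90% against 2.56%; delta left until 30 h, with side product 94.3%, gave 1.36% against 1.99%.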